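1. At 80 min I read complex with four exchanged, and I have to decide which of elm, maple and alder is worth that reading, when a reading is good to 0.5 percentage points.

the same everywhere: starting complex 0.30 M
- Tuesday's: incoming ligand 0.12 M; run made earlier
- Monday's: incoming ligand 0.44 M; run made earlier
- Wednesday's: incoming ligand 1.1 M; run made earlier
- elm: incoming ligand 0.150 M; time 80 min
- maple: incoming ligand 0.900 M; time 80 min
- alder: incoming ligand 1.20 M; time 80 min

| run | time / min | complex with four exchanged / % | complex with one exchanged / % |
|---|---|---|---|
| Tuesday's | 20.0 | 0 | 1.4 |
| Tuesday's | 40.0 | 0 | 1.1 |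
| Tuesday's | 60.0 | 0.9 | 0.6 |
| Tuesday's | 80.0 | 0.3 | 0.2 |
| Monday's | 10.0 | 0.2 | 6.1 |
| Monday's | 30.0 | 0.7 | 2.5 |
| Monday's | 50.0 | 0.7 | 1.7 |
| Monday's | 80.0 | 0.4 | 1.6 |
| Wednesday's | 20.0 | 0 | 1.4 |
| Wednesday's | 40.0 | 1.9 | 0.6 |
| Wednesday's | 60.0 | 5.5 | 1.3 |
| Wednesday's | 80.0 | 7.0 | 0.9 |

(scatter of a reading: 0.5 percentage points)



- complex with four exchanged at the end, in percent of the starting complex charged, for each flask in turn (elm, maple, alder)

2. At the same [starting complex], Monday's flask, with [incoming ligand] 0.44 M, reads 0.4% at 80.0 min, and Wednesday's, with 1.1 M, reads 7.0%. The ln of the ratio of readings over the ln of the ratio of charges gives 3.12. I carry this number as the yield order (an apparent reaction order): the power of [incoming ligand] to which the reading at a fixed time and fixed [starting complex] is taken as proportional.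

3. Monday's reading is loose at 0.5 points, so I also try it one scatter higher, at the same 80.0 min, which gives a looser order of 2.24.

4. Scaling Wednesday's reading by the charge ratio to the power 3.12, I reckon 0.0139% for elm, 3.74% for maple and 9.19% for alder.

5. I spend the reading on maple and alder and keep the reckoned value for elm, because the looser order still puts elm at 0.0809%, below the scatter.

6. The forecast gives 0.1%, 3.8% and 9% on “an apparent order near 3”, and its elm value stands above mine.

7. The flasks give 0.00450% in elm, 3.74% in maple and 8.49% in alder.

    starting complex + incoming ligand ⇌ leaving ligand + complex with one exchanged (K = 0.320, k = 0.160 /M/min)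
    complex with one exchanged + incoming ligand ⇌ leaving ligand + complex with two exchanged (K = 33.0, k = 0.890 /M/min)
    complex with two exchanged + incoming ligand ⇌ leaving ligand + complex with three exchanged (K = 19.0, k = 0.0200 /M/min)
    complex with three exchanged + incoming ligand ⇌ leaving ligand + complex with four exchanged (K = 0.660, k = 0.0120 /M/min)
    starting complex → decomposition product (k = 1.10 × 10⁻⁴ /min)
    complex with one exchanged → over-reaction product (k = 0.240 /min)

8. Carried from maple's result, the order 3.12 gives alder 9.19% against 8.49%, and elm 0.0139% against 0.00450%. In maple, at the concentrations as charged, complex with one exchanged has a forward half-life of 0.87 min towards complex with two exchanged, shorter than the 2.89 min of its loss to over-reaction product. In elm at 80.0 min that forward half-life is 59 min, longer than the loss, and over-reaction product stands at 32.0% against 6.07% of complex with two exchanged.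

(The numbers in the tables are simulated with made-up constants; scatter was added.)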